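The pyranone ring (O1, C2, C3, C4, C4a, C8a) is simplified by taking out C3, its only unsubstituted CH2, as a carbene. This leaves the five-membered ring of a commercial coumaranone. Forward, C3 is added across the C2–C4 enol double bond of a 3-silyloxybenzofuran. The resulting silyloxycyclopropane masks the ketone, so C6, the C–H between two MOM ethers, can be lithiated and prenylated. Iron(III) then breaks the shared C2–C4 bond, because O1 stabilises the radical at C2. In one operation the five-membered ring becomes six-membered and the C2=C3 acceptor appears. Rhodium-catalysed asymmetric arylation at C2 joins ring B and sets the stereocentre.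

Key step: step 5

Remark: 4,6-dihydroxy-1-benzofuran-3(2H)-one is taken as a purchasable compound. Flavanone numbering is used for 8, 9, 16 and 17, and cyclopropa[b]benzofuran numbering for 4, 6 and 7.

Step 1
Reactants: 1 4,6-dihydroxy-1-benzofuran-3(2H)-one
Product: 2 4,6-bis(methoxymethoxy)-1-benzofuran-3(2H)-one
Conditions: MOMCl (excess), i-Pr2NEt, CH2Cl2, 0 °C to reflux
Reagents that add atoms: chloromethyl methyl ether COCCl
Why: Double O-alkylation (MOM ether formation) in which the amine base deprotonates only the phenols, the chelated 4-OH reacting last on warming, so that C2 of the coumaranone should stay untouched.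

Step 2
Reactants: 2 4,6-bis(methoxymethoxy)-1-benzofuran-3(2H)-one
Product: 3 4,6-bis(methoxymethoxy)-3-(triethylsilyloxy)-1-benzofuran
Conditions: TESOTf, Et3N (excess), CH2Cl2, 0 °C
Reagents that add atoms: triethylsilyl trifluoromethanesulfonate CC[Si](CC)(CC)OS(=O)(=O)C(F)(F)F
Why: Soft enolisation with a silyl triflate and an amine, in which the ketone can enolise only towards C2 and the silyl enol ether gains benzofuran aromaticity, while excess amine protects the MOM acetals from the triflate.

Step 3
Reactants: 3 4,6-bis(methoxymethoxy)-3-(triethylsilyloxy)-1-benzofuran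
Product: 4 rac-4,6-bis(methoxymethoxy)-6b-(triethylsilyloxy)-1a,6b-dihydro-1H-cyclopropa[b][1]benzofuran
Conditions: Et2Zn, CH2I2, CH2Cl2–Et2O, 0 °C to rt
Reagents that add atoms: diiodomethane ICI
Why: Simmons–Smith cyclopropanation (Furukawa variant), in which the electrophilic zinc carbenoid should add to the furan C2=C3 bond (silyl enol ether and aryl vinyl ether at once, the only non-benzenoid π bond); the fusion is cis by necessity and the racemic nature of 4 is irrelevant because both centres disappear in step 5.

Step 4
Reactants: 4 rac-4,6-bis(methoxymethoxy)-6b-(triethylsilyloxy)-1a,6b-dihydro-1H-cyclopropa[b][1]benzofuran; 5 1-bromo-3-methylbut-2-ene (prenyl bromide)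
Product: 7 rac-4,6-bis(methoxymethoxy)-5-(3-methylbut-2-en-1-yl)-6b-(triethylsilyloxy)-1a,6b-dihydro-1H-cyclopropa[b][1]benzofuran, via aryllithium 6 (not isolated)
Conditions: n-BuLi, TMEDA, THF, 0 °C; then 5, −78 °C to rt
Reagents that add atoms: none
Why: Directed ortho-metalation followed by SN2 alkylation, in which C5–H lies between two chelating OMOM groups and should be removed in preference to C3–H (one OMOM group and the ring oxygen), and the silyl cyclopropyl ether, unlike a ketone or a chromone, tolerates butyllithium.

Step 5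
Reactants: 7 rac-4,6-bis(methoxymethoxy)-5-(3-methylbut-2-en-1-yl)-6b-(triethylsilyloxy)-1a,6b-dihydro-1H-cyclopropa[b][1]benzofuran
Product: 9 5,7-bis(methoxymethoxy)-6-(3-methylbut-2-en-1-yl)-4H-chromen-4-one, via 2-chlorochromanone 8 (not isolated)
Conditions: FeCl3 (2.2 equiv), pyridine, DMF, 0 °C to rt; then NaOAc, MeOH, 40 °C
Reagents that add atoms: none
Why: Chloride-assisted exchange at silicon gives an iron(III) cyclopropanolate, and inner-sphere electron transfer produces the cyclopropyloxy radical at C6b (the future C4). β-Scission takes the bond shared by the three- and five-membered rings (C1a–C6b, that is C2–C4), because this gives the secondary radical at C2 stabilised by the lone pair of O1 together with an aryl-conjugated ketone, while the primary radical from cleavage of the outer bond can return through the same oxy radical (Dowd–Beckwith manifold). A second FeCl3 transfers chlorine to C2, and the α-chloro ether 8 loses HCl to acetate to give the chromone. The closest known reaction type is the Saegusa ring enlargement of 1-silyloxybicyclo[n.1.0]alkanes to 2-cycloalkenones, here with n = 3 and one ring oxygen. No ring is closed and no stereocentre is made: the five- and three-membered rings merge into the six-membered ring, and the two stereocentres of racemic 7 are erased. The step needs chemoselectivity for the Si–O–cyclopropane unit over the prenyl group and the MOM acetals, which the DMF/pyridine-tempered iron salt, the inner-sphere mechanism and the distance between C2 and the C6 side chain should secure.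

Step 6
Reactants: 10 benzene-1,2-diol (catechol)
Product: 11 1,2-bis(methoxymethoxy)benzene
Conditions: MOMCl, i-Pr2NEt, CH2Cl2, 0 °C to rt
Reagents that add atoms: chloromethyl methyl ether COCCl
Why: Double O-alkylation (MOM ether formation) of two unhindered phenols, which installs the directing groups for step 7 and the same acid-labile protection as on ring A.

Step 7
Reactants: 11 1,2-bis(methoxymethoxy)benzene; 5 1-bromo-3-methylbut-2-ene (prenyl bromide)
Product: 13 1,2-bis(methoxymethoxy)-3-(3-methylbut-2-en-1-yl)benzene, via aryllithium 12 (not isolated)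
Conditions: n-BuLi, THF, 0 °C; then 5, −78 °C to rt
Reagents that add atoms: none
Why: Directed ortho-metalation next to an OMOM group (the two ortho positions are equivalent) followed by SN2 alkylation with the primary allylic bromide, which should give the linear prenyl arene.

Step 8
Reactants: 13 1,2-bis(methoxymethoxy)-3-(3-methylbut-2-en-1-yl)benzene
Product: 15 [3,4-bis(methoxymethoxy)-5-(3-methylbut-2-en-1-yl)phenyl]boronic acid, via pinacol boronate 14 (not isolated)
Conditions: [Ir(OMe)(cod)]2, dtbpy, B2pin2, THF, 60 °C; then NaIO4, NH4OAc, acetone–H2O, rt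
Reagents that add atoms: bis(pinacolato)diboron CC1(C)OB(OC1(C)C)B1OC(C)(C)C(C)(C)O1; water O
Why: Iridium-catalysed aromatic C–H borylation under steric control, in which only C5–H of the 1,2,3-trisubstituted ring has no ortho substituent, so boron should enter meta to the prenyl group and para to the inner OMOM group; periodate then removes pinacol under near-neutral conditions that spare acetals and alkene.

Step 9
Reactants: 9 5,7-bis(methoxymethoxy)-6-(3-methylbut-2-en-1-yl)-4H-chromen-4-one; 15 [3,4-bis(methoxymethoxy)-5-(3-methylbut-2-en-1-yl)phenyl]boronic acid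
Product: 16 (2S)-2-[3,4-bis(methoxymethoxy)-5-(3-methylbut-2-en-1-yl)phenyl]-5,7-bis(methoxymethoxy)-6-(3-methylbut-2-en-1-yl)-2,3-dihydro-4H-chromen-4-one
Conditions: [Rh(OH)((S)-MeO-F12-BIPHEP)]2 (cat.), 15 (excess), toluene–H2O, 25–40 °C
Reagents that add atoms: none
Why: Hayashi–Miyaura 1,4-addition, in which the aryl–rhodium species carbometalates C2=C3 on the face left open by the (S)-biaryl bisphosphine (the same spatial sense as with 2-cyclohexenone, which here corresponds to 2S), and near-neutral hydrolysis of the oxa-π-allyl rhodium should avoid β-aryloxide elimination and hence racemisation.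

Step 10
Reactants: 16 (2S)-2-[3,4-bis(methoxymethoxy)-5-(3-methylbut-2-en-1-yl)phenyl]-5,7-bis(methoxymethoxy)-6-(3-methylbut-2-en-1-yl)-2,3-dihydro-4H-chromen-4-one
Product: 17 (2S)-2-[3,4-dihydroxy-5-(3-methylbut-2-en-1-yl)phenyl]-5,7-dihydroxy-6-(3-methylbut-2-en-1-yl)-2,3-dihydro-4H-chromen-4-one (CNP0117506.1)
Conditions: 3 M aq HCl, MeOH, 45 °C, short contact time
Reagents that add atoms: none
Why: Acid-catalysed acetal exchange (MOM cleavage) with methanol as formaldehyde acceptor, in which C2 is not touched because base-induced ring opening is excluded, and the short mild treatment should keep the prenyl groups from cyclising onto the neighbouring phenols.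

Compound list
1 | 4,6-dihydroxy-1-benzofuran-3(2H)-one | O=C1COc2cc(O)cc(O)c12 | starting material
2 | 4,6-bis(methoxymethoxy)-1-benzofuran-3(2H)-one | O=C1COc2cc(OCOC)cc(OCOC)c12 | intermediate
3 | 4,6-bis(methoxymethoxy)-3-(triethylsilyloxy)-1-benzofuran | CC[Si](CC)(CC)Oc1coc2cc(OCOC)cc(OCOC)c12 | intermediate
4 | rac-4,6-bis(methoxymethoxy)-6b-(triethylsilyloxy)-1a,6b-dihydro-1H-cyclopropa[b][1]benzofuran (cis-fused, racemic) | CC[Si](CC)(CC)OC12CC1Oc1cc(OCOC)cc(OCOC)c12 | intermediate
5 | 1-bromo-3-methylbut-2-ene (prenyl bromide) | CC(C)=CCBr | starting material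
6 | 5-lithio derivative of 4 (racemic, not isolated) | CC[Si](CC)(CC)OC12CC1Oc1cc(OCOC)c([Li])c(OCOC)c12 | intermediate
7 | rac-4,6-bis(methoxymethoxy)-5-(3-methylbut-2-en-1-yl)-6b-(triethylsilyloxy)-1a,6b-dihydro-1H-cyclopropa[b][1]benzofuran | CC[Si](CC)(CC)OC12CC1Oc1cc(OCOC)c(CC=C(C)C)c(OCOC)c12 | intermediate
8 | rac-2-chloro-5,7-bis(methoxymethoxy)-6-(3-methylbut-2-en-1-yl)-2,3-dihydro-4H-chromen-4-one (not isolated) | O=C1CC(Cl)Oc2cc(OCOC)c(CC=C(C)C)c(OCOC)c12 | intermediate
9 | 5,7-bis(methoxymethoxy)-6-(3-methylbut-2-en-1-yl)-4H-chromen-4-one | O=c1ccoc2cc(OCOC)c(CC=C(C)C)c(OCOC)c12 | intermediate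
10 | benzene-1,2-diol (catechol) | Oc1ccccc1O | starting material
11 | 1,2-bis(methoxymethoxy)benzene | COCOc1ccccc1OCOC | intermediate
12 | 3-lithio-1,2-bis(methoxymethoxy)benzene (not isolated) | COCOc1cccc([Li])c1OCOC | intermediate
13 | 1,2-bis(methoxymethoxy)-3-(3-methylbut-2-en-1-yl)benzene | COCOc1cccc(CC=C(C)C)c1OCOC | intermediate
14 | 2-[3,4-bis(methoxymethoxy)-5-(3-methylbut-2-en-1-yl)phenyl]-4,4,5,5-tetramethyl-1,3,2-dioxaborolane (not isolated) | COCOc1cc(cc(CC=C(C)C)c1OCOC)B1OC(C)(C)C(C)(C)O1 | intermediate
15 | [3,4-bis(methoxymethoxy)-5-(3-methylbut-2-en-1-yl)phenyl]boronic acid | COCOc1cc(cc(CC=C(C)C)c1OCOC)B(O)O | intermediate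
16 | (2S)-2-[3,4-bis(methoxymethoxy)-5-(3-methylbut-2-en-1-yl)phenyl]-5,7-bis(methoxymethoxy)-6-(3-methylbut-2-en-1-yl)-2,3-dihydro-4H-chromen-4-one | CC(C)=CCc1cc([C@@H]2CC(=O)c3c(cc(OCOC)c(CC=C(C)C)c3OCOC)O2)cc(OCOC)c1OCOC | intermediate
17 | (2S)-2-[3,4-dihydroxy-5-(3-methylbut-2-en-1-yl)phenyl]-5,7-dihydroxy-6-(3-methylbut-2-en-1-yl)-2,3-dihydro-4H-chromen-4-one | CC(C)=CCc1cc([C@@H]2CC(=O)c3c(cc(O)c(CC=C(C)C)c3O)O2)cc(O)c1O | target

Total step count: 10
Longest linear sequence: 7 steps (1, 2, 3, 4, 5, 9, 10)

Steps most likely to fail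

1. Step 5. The iron chloride may act as a Lewis acid and strip MOM acetals. The HCl released may add across the prenyl double bond, and part of the material may be lost through the outer cyclopropane bond.
The fallback sets out from 7 and comes back at 9, and it separates ring enlargement from oxidation. Buffered fluoride (TBAF, AcOH, THF, 0 °C) frees the cyclopropanol F1. A redox-neutral, proton-coupled electron-transfer ring opening follows (iridium photocatalyst, collidine, catalytic thiophenol, blue light). Such ring openings are known for cycloalkanols that carry an electron-rich aryl group on the carbinol carbon. It passes through the same oxy radical and the same C2 radical but ends by hydrogen transfer, giving the chroman-4-one F2 under neutral, chloride-free conditions. The C2=C3 bond is then introduced separately: LDA at −78 °C, then N-tert-butylbenzenesulfinimidoyl chloride (Mukaiyama dehydrogenation), to give 9.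

2. Step 4. Metalation may also take place at the other doubly flanked position (C3–H, between one OMOM group and the ring oxygen). That would carry the prenyl group to the later C8.
The fallback sets out from 1 and comes back at 7. It fixes the position by a sigmatropic shift instead of by a metalation.
- The non-chelated 6-OH is protected first (1 equiv MOMCl) to give the mono-MOM ether F3.
- Allyl bromide and K2CO3 give the 4-O-allyl ether F4.
- Aromatic Claisen rearrangement (N,N-diethylaniline, heat), for which C5 is the only free ortho position, gives the 5-allyl phenol F5.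
- MOM protection gives the bis-MOM ketone F6.
- Silylation as in step 2 gives the silyloxybenzofuran F7.
- Cyclopropanation as in step 3, the monosubstituted alkene being the least reactive π bond, gives the allyl cyclopropane F8.
- Cross metathesis with 2-methyl-2-butene (Grubbs second-generation catalyst) gives 7.

3. Step 9. Carbometalation of the electron-rich, peri-substituted chromone may be slow. The rhodium enolate may open by β-aryloxide elimination, with erosion of enantiopurity.
The fallback sets out from 9 and 15 and comes back at 16. It replaces enantioselective C–C bond formation by a kinetic resolution. A more electrophilic achiral cationic palladium(II) catalyst (Pd(OCOCF3)2, 2,2'-bipyridine, aqueous dichloroethane, 60 °C) gives the racemic flavanone F9. Noyori–Ikariya transfer hydrogenation (Cp*RhCl[(R,R)-TsDPEN], HCO2H–Et3N) should reduce the (2R) enantiomer faster, to the cis-flavan-4-ol F10. Unreacted (2S)-16 is then separated by chromatography.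

Further compounds
F1 | step 5 | rac-4,6-bis(methoxymethoxy)-5-(3-methylbut-2-en-1-yl)-1a,6b-dihydro-1H-cyclopropa[b][1]benzofuran-6b-ol | OC12CC1Oc1cc(OCOC)c(CC=C(C)C)c(OCOC)c12
F2 | step 5 | 5,7-bis(methoxymethoxy)-6-(3-methylbut-2-en-1-yl)-2,3-dihydro-4H-chromen-4-one | O=C1CCOc2cc(OCOC)c(CC=C(C)C)c(OCOC)c12
F3 | step 4 | 4-hydroxy-6-(methoxymethoxy)-1-benzofuran-3(2H)-one | O=C1COc2cc(OCOC)cc(O)c12
F4 | step 4 | 6-(methoxymethoxy)-4-(prop-2-en-1-yloxy)-1-benzofuran-3(2H)-one | O=C1COc2cc(OCOC)cc(OCC=C)c12
F5 | step 4 | 4-hydroxy-6-(methoxymethoxy)-5-(prop-2-en-1-yl)-1-benzofuran-3(2H)-one | O=C1COc2cc(OCOC)c(CC=C)c(O)c12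
F6 | step 4 | 4,6-bis(methoxymethoxy)-5-(prop-2-en-1-yl)-1-benzofuran-3(2H)-one | O=C1COc2cc(OCOC)c(CC=C)c(OCOC)c12
F7 | step 4 | 4,6-bis(methoxymethoxy)-5-(prop-2-en-1-yl)-3-(triethylsilyloxy)-1-benzofuran | CC[Si](CC)(CC)Oc1coc2cc(OCOC)c(CC=C)c(OCOC)c12
F8 | step 4 | rac-4,6-bis(methoxymethoxy)-5-(prop-2-en-1-yl)-6b-(triethylsilyloxy)-1a,6b-dihydro-1H-cyclopropa[b][1]benzofuran | CC[Si](CC)(CC)OC12CC1Oc1cc(OCOC)c(CC=C)c(OCOC)c12
F9 | step 9 | rac-2-[3,4-bis(methoxymethoxy)-5-(3-methylbut-2-en-1-yl)phenyl]-5,7-bis(methoxymethoxy)-6-(3-methylbut-2-en-1-yl)-2,3-dihydro-4H-chromen-4-one | CC(C)=CCc1cc(C2CC(=O)c3c(cc(OCOC)c(CC=C(C)C)c3OCOC)O2)cc(OCOC)c1OCOC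
F10 | step 9 | (2R,4R)-2-[3,4-bis(methoxymethoxy)-5-(3-methylbut-2-en-1-yl)phenyl]-5,7-bis(methoxymethoxy)-6-(3-methylbut-2-en-1-yl)-3,4-dihydro-2H-chromen-4-ol | CC(C)=CCc1cc([C@H]2C[C@@H](O)c3c(cc(OCOC)c(CC=C(C)C)c3OCOC)O2)cc(OCOC)c1OCOC
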